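**Plan**
- Cuts (chromone numbering of the target: O1, C2, C3, C4, C4a, C5–C8, C8a): first C8a–C8 (carbocycle), then O1–C8a and C2–C3 (γ-pyranone ring), then C4a–C5 (chain to enone).
- Forward: the L-threitol aldehyde (C5–C8) and but-3-yn-2-one are joined by an iodo-aldol reaction (C4a–C5). Enolate acylation with the cinnamoyl chloride and O1–C8a closure give the pyranone ring. C8a–H is turned into C8a–I, C8 is oxidised to the aldehyde, and the carbocycle is closed last.
- Enabling feature: in the γ-pyranone ring C8a is the β-carbon of the vinylogous ester O1–C8a=C4a–C4=O and carries the only ring C–H next to O1, so it can be made a vinyl iodide and then a vinylchromium nucleophile. C8 is a carbinol carbon four atoms along the chain from C4a, so it maps onto an aldehyde and the six-membered ring closes by intramolecular vinyl addition to C=O.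
- Stereochemistry: C6 and C7 come from L-tartaric acid (2,3-O-isopropylidene-L-threitol). C5 is set by Felkin–Anh addition to the α-alkoxy aldehyde. C8 is set in the ring closure on the half-chair fixed by the trans-acetonide.
- Helpers: the side chain is carried as the (E)-styryl group, so there is no acidic CH2 beside the pyranone during zincation. It is saturated at the end in the hydrogenation that also removes both benzyl ethers; the acetonide is hydrolysed last.

Key step: step 11

Remark: atoms are named by the chromone numbering of the target throughout, also in open-chain intermediates.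

Step 1
Reactants: 1 (4S,5S)-2,2-dimethyl-1,3-dioxolane-4,5-dimethanol
Product: 2 mono-TBS ether of 1
Conditions: NaH (1.0 equiv), THF, 0 °C; then TBSCl (1.0 equiv), 0 to 25 °C
Reagents that add atoms: tert-butyldimethylsilyl chloride, CC(C)(C)[Si](C)(C)Cl
Why: Williamson-type O-silylation of the monosodium alkoxide of a C2-symmetric diol gives the same monosilyl ether whichever hydroxyl reacts, and no stereocentre is touched.

Step 2
Reactants: 2 mono-TBS ether
Product: 3 (4R,5S)-5-(silyloxymethyl)-2,2-dimethyl-1,3-dioxolane-4-carbaldehyde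
Conditions: Dess–Martin periodinane, pyridine, CH2Cl2, 0 to 25 °C
Reagents that add atoms: none
Why: Dess–Martin oxidation takes the primary alcohol to the aldehyde (future C5) under buffered, non-epimerising conditions that spare the acetonide and the silyl ether.

Step 3
Reactants: 3 aldehyde; 4 but-3-yn-2-one
Product: 5 (Z)-β-iodo enone alcohol (C4a–C5 bond, 5S)
Conditions: MgI2 (1.3 equiv), CH2Cl2, −78 to 0 °C
Reagents that add atoms: magnesium diiodide, [Mg+2].[I-].[I-]
Why: Iodo-aldol reaction (halo-aldol variant of the Morita–Baylis–Hillman reaction): iodide adds to the ynone terminus (future C8a), the magnesium iodoallenolate attacks the aldehyde through its α-carbon (future C4a), and Felkin–Anh approach anti to the α-C–O bond of the dioxolane sets C5 anti to O6, as the target needs.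

Step 4
Reactants: 5 iodo enone alcohol
Product: 6 C5 benzyl ether of 5
Conditions: BnOC(=NH)CCl3 (1.5 equiv), CF3SO3H (5 mol%), CH2Cl2/cyclohexane, 0 °C
Reagents that add atoms: benzyl 2,2,2-trichloroacetimidate, N=C(OCc1ccccc1)C(Cl)(Cl)Cl
Why: Acid-catalysed O-benzylation with the trichloroacetimidate needs no base, so the base-sensitive β-hydroxy iodoenone is protected without elimination and C5 is untouched.

Step 5
Reactants: 7 3-(benzyloxy)-4-methoxybenzaldehyde; 8 malonic acid
Product: 9 (E)-3-[3-(benzyloxy)-4-methoxyphenyl]prop-2-enoic acid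
Conditions: pyridine, piperidine (cat.), 100 °C
Reagents that add atoms: none
Why: Knoevenagel–Doebner condensation with decarboxylation gives the (E)-cinnamic acid; the aryl benzyl ether is inert.

Step 6
Reactants: 9 cinnamic acid
Product: 10 (E)-3-[3-(benzyloxy)-4-methoxyphenyl]prop-2-enoyl chloride
Conditions: (COCl)2, DMF (cat.), CH2Cl2, 0 to 25 °C
Reagents that add atoms: oxalyl chloride, O=C(Cl)C(Cl)=O
Why: Acid chloride formation through the Vilsmeier-type chloroiminium catalyst proceeds at room temperature without touching the alkene or the ethers.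

Step 7
Reactants: 6 benzyl-protected iodo enone; 10 acid chloride
Product: 12 2-styryl-5-substituted 4H-pyran-4-one, via iodovinyl diketone 11 (not isolated)
Conditions: LiN(SiMe3)2 (2.2 equiv), THF, −78 °C; then 10, −78 to 25 °C
Reagents that add atoms: none
Why: Claisen-type C-acylation of the kinetic lithium enolate of the methyl ketone forms C2–C3, and the enolate oxygen of the resulting 1,3-diketone then displaces the vinylic iodide at C8a by addition–elimination (O1–C8a), the ring closure known for β-alkoxyvinyl and β-halovinyl 1,3-diketones, to give the γ-pyranone with all stereocentres untouched.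

Step 8
Reactants: 12 pyranone
Product: 14 2-iodo-4H-pyran-4-one (iodine on C8a), via pyranylzinc amide 13 (not isolated)
Conditions: TMP2Zn·2MgCl2·2LiCl (1.1 equiv; TMP = 2,2,6,6-tetramethylpiperidide), THF, −30 to 0 °C; then I2, 0 °C
Reagents that add atoms: iodine, II
Why: Directed zincation of chromones and γ-pyranones with this magnesium chloride-containing amide base takes place at the ring C–H next to the ring oxygen, here C8a–H only, the styryl side chain offering no acidic sp3 C–H, and iodolysis of the C–Zn bond gives the vinyl iodide needed for the ring closure.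

Step 9
Reactants: 14 iodopyranone silyl ether
Product: 15 iodopyranone primary alcohol
Conditions: HF·pyridine, pyridine, THF, 0 to 25 °C
Reagents that add atoms: none
Why: Pyridine-buffered HF cleaves the primary silyl ether selectively and, lacking a free nucleophilic fluoride, does not displace the vinylic iodide or open the acetonide.

Step 10
Reactants: 15 primary alcohol
Product: 16 iodopyranone aldehyde (C8 = CHO)
Conditions: Dess–Martin periodinane, pyridine, CH2Cl2, 0 to 25 °C
Reagents that add atoms: none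
Why: Dess–Martin oxidation gives the α-alkoxy aldehyde (C8) under buffered conditions that do not epimerise C7 and leave the iodopyranone intact.

Step 11
Reactants: 16 iodopyranone aldehyde
Product: 18 protected tetrahydrochromone (C8a–C8 bond, 8S alcohol), via vinylchromium species 17 (not isolated)
Conditions: CrCl2 (6 equiv), NiCl2 (5 mol%), degassed DMF, 0.005 M, 25 °C
Reagents that add atoms: none
Why: Zerovalent nickel, formed from NiCl2 and CrCl2, inserts into the C8a–I bond of the 2-iodo-γ-pyranone, transmetalation gives the vinylchromium species 17, and this adds to the C8 aldehyde through a chromium-bridged transition state. The closest known reaction type is the intramolecular Nozaki–Hiyama–Kishi cyclisation of vinyl iodides, β-iodo enones included, onto aldehydes to give cyclohexenols. The carbocycle (C4a, C5, C6, C7, C8, C8a) closes in a 6-exo-trig mode at the aldehyde carbon, with C8a=C4a inside the new ring. The new stereocentre C8 is under substrate control: the trans-fused acetonide holds O6 and O7 diequatorial and so fixes one half-chair, and the chromium-bound carbonyl oxygen must lie near the pyranone plane (pseudo-equatorial), which places O8 trans to O7. The step needs activation of C–I in the presence of the aldehyde, the pyranone carbonyl and the styryl alkene, which the chromium and nickel pair provides, and ring closure over intermolecular coupling, which high dilution and the cis arrangement of the C4a chain and the C8a metal on the ring double bond secure.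

Step 12
Reactants: 18 protected tetrahydrochromone
Product: 19 6,7-acetonide of the target
Conditions: H2 (1 atm), Pd(OH)2/C, EtOAc/MeOH, 25 °C
Reagents that add atoms: none
Why: Heterogeneous hydrogenation saturates the disubstituted styryl alkene and hydrogenolyses both benzyl ethers, while the more substituted, electron-poor pyranone double bonds are not reduced, as in the known conversion of 2-styrylchromones into 2-(2-phenylethyl)chromones.

Step 13
Reactants: 19 acetonide
Product: 20 CNP0224308.1
Conditions: AcOH/H2O (4:1), 40 °C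
Reagents that add atoms: none
Why: Mild aqueous acid hydrolyses the strained trans-fused dioxolane to the 6,7-diol without ionising the C5 and C8 carbinols, so all four stereocentres are kept.

**Compound list**
1 | (4S,5S)-2,2-dimethyl-1,3-dioxolane-4,5-dimethanol (2,3-O-isopropylidene-L-threitol) | OC[C@@H]1OC(C)(C)O[C@H]1CO | starting material
2 | [(4S,5S)-5-({[tert-butyl(dimethyl)silyl]oxy}methyl)-2,2-dimethyl-1,3-dioxolan-4-yl]methanol | CC(C)(C)[Si](C)(C)OC[C@@H]1OC(C)(C)O[C@H]1CO | intermediate
3 | (4R,5S)-5-({[tert-butyl(dimethyl)silyl]oxy}methyl)-2,2-dimethyl-1,3-dioxolane-4-carbaldehyde | CC(C)(C)[Si](C)(C)OC[C@@H]1OC(C)(C)O[C@H]1C=O | intermediate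
4 | but-3-yn-2-one | CC(=O)C#C | starting material
5 | (3Z)-3-{(S)-[(4S,5S)-5-({[tert-butyl(dimethyl)silyl]oxy}methyl)-2,2-dimethyl-1,3-dioxolan-4-yl](hydroxy)methyl}-4-iodobut-3-en-2-one | CC(=O)/C(=C\I)[C@H](O)[C@@H]1OC(C)(C)O[C@H]1CO[Si](C)(C)C(C)(C)C | intermediate
6 | (3Z)-3-{(S)-(benzyloxy)[(4S,5S)-5-({[tert-butyl(dimethyl)silyl]oxy}methyl)-2,2-dimethyl-1,3-dioxolan-4-yl]methyl}-4-iodobut-3-en-2-one | CC(=O)/C(=C\I)[C@H](OCc1ccccc1)[C@@H]1OC(C)(C)O[C@H]1CO[Si](C)(C)C(C)(C)C | intermediate
7 | 3-(benzyloxy)-4-methoxybenzaldehyde | COc1ccc(C=O)cc1OCc1ccccc1 | starting material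
8 | malonic acid | OC(=O)CC(=O)O | starting material
9 | (2E)-3-[3-(benzyloxy)-4-methoxyphenyl]prop-2-enoic acid | COc1ccc(/C=C/C(=O)O)cc1OCc1ccccc1 | intermediate
10 | (2E)-3-[3-(benzyloxy)-4-methoxyphenyl]prop-2-enoyl chloride | COc1ccc(/C=C/C(Cl)=O)cc1OCc1ccccc1 | intermediate
11 | (1E,6Z)-1-[3-(benzyloxy)-4-methoxyphenyl]-6-{(S)-(benzyloxy)[(4S,5S)-5-({[tert-butyl(dimethyl)silyl]oxy}methyl)-2,2-dimethyl-1,3-dioxolan-4-yl]methyl}-7-iodohepta-1,6-diene-3,5-dione | COc1ccc(/C=C/C(=O)CC(=O)/C(=C\I)[C@H](OCc2ccccc2)[C@@H]2OC(C)(C)O[C@H]2CO[Si](C)(C)C(C)(C)C)cc1OCc1ccccc1 | intermediate (not isolated)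
12 | 2-{(E)-2-[3-(benzyloxy)-4-methoxyphenyl]ethenyl}-5-{(S)-(benzyloxy)[(4S,5S)-5-({[tert-butyl(dimethyl)silyl]oxy}methyl)-2,2-dimethyl-1,3-dioxolan-4-yl]methyl}-4H-pyran-4-one | O=c1cc(/C=C/c2ccc(OC)c(OCc3ccccc3)c2)occ1[C@H](OCc1ccccc1)[C@@H]1OC(C)(C)O[C@H]1CO[Si](C)(C)C(C)(C)C | intermediate
13 | zinc 2,2,6,6-tetramethylpiperidide of 12 metalated at C8a (pyran C6) | O=c1cc(/C=C/c2ccc(OC)c(OCc3ccccc3)c2)oc([Zn]N2C(C)(C)CCCC2(C)C)c1[C@H](OCc1ccccc1)[C@@H]1OC(C)(C)O[C@H]1CO[Si](C)(C)C(C)(C)C | intermediate (not isolated)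
14 | 3-{(S)-(benzyloxy)[(4S,5S)-5-({[tert-butyl(dimethyl)silyl]oxy}methyl)-2,2-dimethyl-1,3-dioxolan-4-yl]methyl}-6-{(E)-2-[3-(benzyloxy)-4-methoxyphenyl]ethenyl}-2-iodo-4H-pyran-4-one | O=c1cc(/C=C/c2ccc(OC)c(OCc3ccccc3)c2)oc(I)c1[C@H](OCc1ccccc1)[C@@H]1OC(C)(C)O[C@H]1CO[Si](C)(C)C(C)(C)C | intermediate
15 | 3-{(S)-(benzyloxy)[(4S,5S)-5-(hydroxymethyl)-2,2-dimethyl-1,3-dioxolan-4-yl]methyl}-6-{(E)-2-[3-(benzyloxy)-4-methoxyphenyl]ethenyl}-2-iodo-4H-pyran-4-one | O=c1cc(/C=C/c2ccc(OC)c(OCc3ccccc3)c2)oc(I)c1[C@H](OCc1ccccc1)[C@@H]1OC(C)(C)O[C@H]1CO | intermediate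
16 | (4R,5S)-5-{(S)-(benzyloxy)[6-{(E)-2-[3-(benzyloxy)-4-methoxyphenyl]ethenyl}-2-iodo-4-oxo-4H-pyran-3-yl]methyl}-2,2-dimethyl-1,3-dioxolane-4-carbaldehyde | O=c1cc(/C=C/c2ccc(OC)c(OCc3ccccc3)c2)oc(I)c1[C@H](OCc1ccccc1)[C@@H]1OC(C)(C)O[C@H]1C=O | intermediate
17 | dichlorochromium species of 16 with chromium in place of iodine at C8a | O=c1cc(/C=C/c2ccc(OC)c(OCc3ccccc3)c2)oc([Cr](Cl)Cl)c1[C@H](OCc1ccccc1)[C@@H]1OC(C)(C)O[C@H]1C=O | intermediate (not isolated)
18 | (5S,6S,7S,8S)-5-(benzyloxy)-2-{(E)-2-[3-(benzyloxy)-4-methoxyphenyl]ethenyl}-8-hydroxy-6,7-(isopropylidenedioxy)-5,6,7,8-tetrahydro-4H-chromen-4-one (5,6-cis, 6,7-trans, 7,8-trans; the 7S descriptor differs from the target's 7R only through CIP priority) | COc1ccc(/C=C/c2cc(=O)c3c(o2)[C@@H](O)[C@@H]4OC(C)(C)O[C@H]4[C@H]3OCc5ccccc5)cc1OCc6ccccc6 | intermediate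
19 | (5S,6S,7S,8S)-5,8-dihydroxy-2-[2-(3-hydroxy-4-methoxyphenyl)ethyl]-6,7-(isopropylidenedioxy)-5,6,7,8-tetrahydro-4H-chromen-4-one | COc1ccc(CCc2cc(=O)c3c(o2)[C@@H](O)[C@@H]4OC(C)(C)O[C@H]4[C@H]3O)cc1O | intermediate
20 | (5S,6S,7R,8S)-5,6,7,8-tetrahydroxy-2-[2-(3-hydroxy-4-methoxyphenyl)ethyl]-5,6,7,8-tetrahydro-4H-chromen-4-one (CNP0224308.1) | COc1ccc(CCc2cc(=O)c3c(o2)[C@@H](O)[C@H](O)[C@@H](O)[C@H]3O)cc1O | target

**Step count**
Total: 13 steps. Longest linear sequence: 11 steps (steps 1–4 and 7–13, from 1); steps 5 and 6 form the side branch.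

**Steps most likely to fail**

Step 8. The zincation may take place at the carbonyl-flanked C3–H in place of C8a–H, or may be slow at the hindered C8a–H beside the branched C4a substituent. The fallback avoids metalation and uses the native electrophilicity of C8a. It sets out from 12 and comes back at 18. Desilylation of 12 with HF·pyridine gives the primary alcohol F1. Dess–Martin oxidation gives the aldehyde F2, which still carries C8a–H. Bu3SnH with AIBN in benzene at 80 °C generates the O-stannyl ketyl radical at C8, which adds to C8a in a 6-endo ketyl–enone cyclisation. The resulting C4a radical is quenched by the tin hydride rather than becoming an enolate, so the C5 benzyloxy group is not eliminated; work-up gives the 4a,8a-dihydro compound F3. Dehydrogenation with Pd(OCOCF3)2 and O2 in DMSO, as used for dihydropyranones and flavanones, restores the pyranone and gives 18.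

Step 11. The ring closure may show poor facial selectivity at C8. The fallback sets C8 by reduction and not in the C–C bond formation. It sets out from 16 and comes back at 18. The cyclisation is run as in step 11 without regard to C8, giving 18 together with its C8 epimer F4. Dess–Martin oxidation converges the mixture on the C8 ketone F5. Luche reduction (NaBH4, CeCl3·7H2O, MeOH, −78 °C) delivers hydride axially on the acetonide-locked half-chair and should give the pseudo-equatorial alcohol 18.

Step 3. Magnesium chelation may erode facial selectivity at C5, and the Lewis acid may open the acetonide. The fallback forms C4a–C5 with a non-chelating vinylchromium nucleophile and uses methoxide, not iodide, as the leaving group on C8a. It sets out from 3 and comes back at 12. Commercial (E)-4-methoxybut-3-en-2-one is α-iodinated (I2, pyridine, CH2Cl2) to (Z)-3-iodo-4-methoxybut-3-en-2-one F6. Intermolecular Nozaki–Hiyama–Kishi coupling of F6 with 3 (CrCl2, cat. NiCl2, DMF), under Felkin–Anh control, gives the methoxy enone alcohol F7. Benzylation as in step 4 gives F8. Acylation with 10 as in step 7 gives the methoxyvinyl diketone F9, which closes to 12 with catalytic CF3CO2H by loss of methanol.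

**Further compounds**
F1 | step 8 | 5-{(S)-(benzyloxy)[(4S,5S)-5-(hydroxymethyl)-2,2-dimethyl-1,3-dioxolan-4-yl]methyl}-2-{(E)-2-[3-(benzyloxy)-4-methoxyphenyl]ethenyl}-4H-pyran-4-one | O=c1cc(/C=C/c2ccc(OC)c(OCc3ccccc3)c2)occ1[C@H](OCc1ccccc1)[C@@H]1OC(C)(C)O[C@H]1CO
F2 | step 8 | (4R,5S)-5-{(S)-(benzyloxy)[6-{(E)-2-[3-(benzyloxy)-4-methoxyphenyl]ethenyl}-4-oxo-4H-pyran-3-yl]methyl}-2,2-dimethyl-1,3-dioxolane-4-carbaldehyde | O=c1cc(/C=C/c2ccc(OC)c(OCc3ccccc3)c2)occ1[C@H](OCc1ccccc1)[C@@H]1OC(C)(C)O[C@H]1C=O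
F3 | step 8 | 4a,8a-dihydro derivative of 18 (C5 to C8 as in 18; C4a and C8a not defined) | COc1ccc(/C=C/C2=CC(=O)C3C(O2)[C@@H](O)[C@@H]4OC(C)(C)O[C@H]4[C@H]3OCc5ccccc5)cc1OCc6ccccc6
F4 | step 11 | C8 epimer of 18 (8R; 7,8-cis) | COc1ccc(/C=C/c2cc(=O)c3c(o2)[C@H](O)[C@@H]4OC(C)(C)O[C@H]4[C@H]3OCc5ccccc5)cc1OCc6ccccc6
F5 | step 11 | 8-oxo compound from 18 and F4 (C5, C6, C7 as in 18) | COc1ccc(/C=C/c2cc(=O)c3c(o2)C(=O)[C@@H]4OC(C)(C)O[C@H]4[C@H]3OCc5ccccc5)cc1OCc6ccccc6
F6 | step 3 | (Z)-3-iodo-4-methoxybut-3-en-2-one | CC(=O)/C(I)=C/OC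
F7 | step 3 | (3E)-3-{(S)-[(4S,5S)-5-({[tert-butyl(dimethyl)silyl]oxy}methyl)-2,2-dimethyl-1,3-dioxolan-4-yl](hydroxy)methyl}-4-methoxybut-3-en-2-one | CC(=O)/C(=C/OC)[C@H](O)[C@@H]1OC(C)(C)O[C@H]1CO[Si](C)(C)C(C)(C)C
F8 | step 3 | (3E)-3-{(S)-(benzyloxy)[(4S,5S)-5-({[tert-butyl(dimethyl)silyl]oxy}methyl)-2,2-dimethyl-1,3-dioxolan-4-yl]methyl}-4-methoxybut-3-en-2-one | CC(=O)/C(=C/OC)[C@H](OCc1ccccc1)[C@@H]1OC(C)(C)O[C@H]1CO[Si](C)(C)C(C)(C)C
F9 | step 3 | (1E,6E)-1-[3-(benzyloxy)-4-methoxyphenyl]-6-{(S)-(benzyloxy)[(4S,5S)-5-({[tert-butyl(dimethyl)silyl]oxy}methyl)-2,2-dimethyl-1,3-dioxolan-4-yl]methyl}-7-methoxyhepta-1,6-diene-3,5-dione | COc1ccc(/C=C/C(=O)CC(=O)/C(=C/OC)[C@H](OCc2ccccc2)[C@@H]2OC(C)(C)O[C@H]2CO[Si](C)(C)C(C)(C)C)cc1OCc1ccccc1
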